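The reading at 40 h comes late, so I ask which clocks have run down by then, from the fastest to the slowest.

| flask | substrate | partner | temperature | remark | time |
|---|---|---|---|---|---|
| blue | 33 mM | 36.3 mM | 25 °C | run made earlier |  |
| red | 33 mM | 54 mM | 25 °C | run made earlier |  |
| zeta | 33 mM (fed, over 1.5 h) | 36.3 mM | 25 °C | all else is in the flask from the start; the feed brings no volume worth counting | 40 h |
| delta | 33 mM (fed, over 15 h) | 36.3 mM | 25 °C | all else is in the flask from the start; the feed brings no volume worth counting | 40 h |
| eta | 33 mM (fed, over 15 h) | 36.3 mM |  | the addition at −15 °C, then warmed to 25 °C; the feed brings no volume worth counting | 40 h |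
| epsilon | 33 mM (in portions, 4, over 15 h) | 36.3 mM | 25 °C | first portion at the start, last at 15 h | 40 h |
| theta | 33 mM | 36.3 mM |  | everything together at the start at −15 °C, warmed to 25 °C at 15 h | 40 h |
| alpha | 33 mM | 36.3 mM (fed, over 15 h) | 25 °C | all else is in the flask from the start; the feed brings no volume worth counting | 40 h |

- blue (time / h: product / %, substrate / %): 2.00: 4.2, 33.7; 6.00: 19.8, 4.4; 12.0: 34.0, 1.4; 15.0: 38.5, 0.6; 25.0: 43.9, 1.7
- red (time / h: product / %, substrate / %): 0.833: 0.3, 63.1; 1.50: 2.2, 43.9; 2.50: 6.4, 26.9; 3.00: 11.2, 20.4; 4.00: 17.2, 10.8

(standard deviation of a reading: 1 percentage point)

- which flask leads in amount of product, in percent of the substrate charged ("all alike" within 1.5 percentage points) (zeta / delta / eta / epsilon / theta / alpha / all alike)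
- how much product is there at the end, in percent of the substrate charged: zeta
- how much product is there at the end, in percent of the substrate charged: delta
- how much product is there at the end, in percent of the substrate charged: eta
- how much product is there at the end, in percent of the substrate charged: epsilon
- how much product is there at the end, in percent of the substrate charged: theta
- how much product is there at the end, in percent of the substrate charged: alpha

- the earlier runs do not show what temperature does; that part of a forecast is a guess

The first clock is the substrate's. In blue it falls at 0.509 /h, a lifetime of 1.96 h. In red it falls at 0.557 /h, a factor of 1.09, though red has 1.49 times the partner.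

The product's pace comes next. The mean of blue's readings at 2.00 h and 6.00 h stands for blue at 4.00 h and gives 12.0 %. Red reads 17.2 % there, a factor of 1.43, so I take partner to quicken the product.

The last clock is the tail. Blue's late gains shrink with a lifetime of 6.36 h, a rough reading, longer than the substrate's lifetime. Yet at 25.0 h the readings leave 54.4 % of the charge as neither substrate nor product, more than the product. So I place the fading on the partner's side, with 14.5 mM of product read against 36.3 mM of partner charged.

I read partner as spending itself on its own clock, and I carry one number: the partner yield, product made per partner charged, 39.9 %. If that share does not depend on what else stands in a flask, the final product is the yield times c(partner) over c(substrate). I take the yield from blue's last reading, which carries a scatter of 1 percentage point, and gains may still follow it, so this number is a reading and not a plateau.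

The flasks whose addition or warming ends at 15 h still have 25.0 h after it, which is 3.93 tail lifetimes. That the cold flasks eta and theta wait until warming is a guess. My reckoning gives 43.9 % for zeta, delta, eta, epsilon, theta and alpha, and I name no leader.

The forecast differs: it leads with delta, giving zeta 47 %, delta 54 %, eta 45 %, epsilon 52 %, theta 44 % and alpha 38 %, on the ground that “slow feeding should help modestly by keeping partner high”.

The flasks give zeta 43.4 %, delta 43.3 %, eta 42.9 %, epsilon 43.3 %, theta 42.9 % and alpha 43.2 %, so the answer is all alike.

    partner → second intermediate (k = 3.20 × 10⁻⁵ /s, Ea = 92.0 kJ/mol)
    partner → decomposed reagent (k = 4.90 × 10⁻⁵ /s, Ea = 103 kJ/mol)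
    open intermediate + second intermediate → product (k = 0.00280 /M/s, Ea = 65.0 kJ/mol)
    substrate → open intermediate (k = 1.50 × 10⁻⁴ /s, Ea = 85.0 kJ/mol)
    (constants at 25 °C)

Partner goes to second intermediate at 3.2 × 10⁻⁵ /s and to decomposed reagent at 4.9 × 10⁻⁵ /s, the second way faster, and in delta 22.0 mM of decomposed reagent stands at 40.0 h. That split sends 39.5 % of the partner to second intermediate, beside the partner yield of 39.9 % read from blue. Partner is the limiting reagent in delta, with 0 % of its charge left and 0.0359 mM of second intermediate beside 56.7 % of open intermediate.

For the neighbour of delta with 15 mM of partner, the partner yield of 39.9 % gives 18.1 %. The computed flask ends at 18.0 %.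

The runs were computed for an exercise; noise was put on by code.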